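Numbering used throughout: benzofuran numbering (O1, C2, C3, C3a, C4–C7, C7a); C9 is the exocyclic carbon on C3; ring A is the 3,4,5-trimethoxyphenyl ring, ring B the benzo ring, ring C the dihydrofuran ring. Compound numbers 1–16 are those of the steps below.

## The problem

Target 16 is a 2-aryl-3-(hydroxymethyl)-2,3-dihydrobenzofuran: ring A sits on C2, ring B carries an (E)-3-hydroxyprop-1-enyl chain at C5 (para to O1), and ring C (O1–C2–C3–C3a–C7a) holds the only two stereocentres, C2 (R) and C3 (S), trans to each other. Trans is the thermodynamically preferred arrangement, so C2 can steer C3 whenever the ring-forming step is reversible or C3 is epimerisable. Nothing in the molecule can steer C2, whose absolute configuration must come from a reagent. The C2–O1 bond is a benzylic aryl ether: it ionises under strong Brønsted or Lewis acid, is cleaved by hydrogenolysis, and becomes a β-leaving group for E1cB ring opening under base once C3 carries a carbonyl group. The cinnamyl alcohol is acid-labile, oxidisable and reducible, so it should be made last, which calls for a C5 bromide as a placeholder that survives ring construction. The enabling feature is that C2 is bonded to only three heavy atoms (O1, C3 and the ipso carbon of ring A), so it can be brought in as one benzylic sulfonium ylide carbon and joined to the four-atom unit O1–C7a–C3a–C3 of a 2-(2-nitrovinyl)phenol. The nitromethyl group this leaves on C3 is C9 in masked form, convertible to CH2OH without touching either stereocentre.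

## Retrosynthesis

**Side chain (16 ⇒ 15 ⇒ 13 + 14).** The allylic alcohol of 16 is traced to the methyl cinnamate 15, and the C5–vinyl bond of 15 is cut by a Heck disconnection to aryl bromide 13 and methyl acrylate 14. Carrying an acrylate or allylic alcohol on ring B from the start is the poorer choice: an acrylate would be a second Michael acceptor for the ylide, and neither group would pass unharmed through the nitrosation and hydride steps that adjust C9. The bromide is inert to all of these, and 13 is three carbons simpler. The forward steps must give the E alkene on an electron-rich aryl bromide beside a free primary alcohol, and must reduce the ester 1,2-selectively.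

**C9 oxidation level (13 ⇒ 12 ⇒ 11).** No skeletal bond is cut. The C9–O bond of 13 is traced through carboxylic acid 12 to the C9–N bond of nitro compound 11. The acid is preferred over a Nef aldehyde because an aldehyde on C3 is both epimerisable and prone to E1cB opening of ring C, whereas 12 is formed and reduced under non-basic conditions. Acid 12 is also a crystalline, salt-forming intermediate at which enantiomeric purity can be raised if needed. The forward steps must convert CH2NO2 to CO2H without disturbing C3, and reduce the acid in the presence of the aryl bromide.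

**Ring C (11 ⇒ 8 + 5, key cut).** Both bonds to C2 within the ring, O1–C2 and C2–C3, are cut together, giving nitrovinylphenol 8 and benzylic sulfonium salt 5. Cutting only C2–C3 or only O1–C2 leaves a precursor that already contains both aryl rings and needs its own stereocontrolled assembly. The double cut instead splits the molecule into two halves of similar size, each one bond-forming step from commercial materials, and removes the ring and both stereocentres at once. The forward reaction must do four things:
- the ylide carbon must bond to the nitroalkene carbon on ring B;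
- the phenoxide, not the nitronate, must then displace the sulfide;
- the ring must close trans;
- the chiral sulfide must select one face of the ylide carbon.

**Nitroalkene (8 ⇒ 6 + 7).** The C3=C9 double bond is cut by a Henry condensation to 5-bromosalicylaldehyde 6 and nitromethane 7. No protecting group is needed because the free phenol is exactly what the annulation requires. The forward step only has to give the conjugated E alkene.

**Sulfonium salt (5 ⇒ 3 + 4; 3 ⇒ 2 ⇒ 1).** The S–CH2 bond is cut to C2-symmetric sulfide 3 and benzyl bromide 4. The two ring C–S bonds of 3 are cut to dimesylate 2 and hence to (2S,5S)-hexane-2,5-diol 1, with double inversion in the forward direction. A C2-symmetric sulfide is chosen because its two lone pairs are equivalent, so alkylation gives one sulfonium salt with no stereocentre at sulfur. The forward steps are two substitutions and an S-alkylation.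

## Roads not taken

**Alternative 1:** aryl radical cyclisation with nitroxide trapping.
- Cut: C3–C3a and the C9–O bond.
- Forward: (S)-1-(3,4,5-trimethoxyphenyl)prop-2-en-1-ol A1 is etherified with inversion (Mitsunobu) by 4-bromo-2-iodophenol A2 to give (R)-aryl ether A3. The aryl radical from the iodide of A3 cyclises 5-exo-trig onto the vinyl group, and TEMPO traps the primary C9 radical, giving (2R,3S)-configured A4. N–O cleavage of A4 leads straight to 13.
- Merits: C9 arrives already oxygenated, so A4 is one step from 13 where the chosen plan needs two from 11. The configuration at C2 rests on established carbonyl chemistry, not on an untested induction. In both respects this road is the better one.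
- Weak points:
  - A1 needs its own asymmetric step.
  - The Mitsunobu reaction on a secondary alcohol that is both allylic and benzylic invites SN2′ attack and ion-pair racemisation.
  - The 5-exo closure is under kinetic control with one adjacent stereocentre, so the trans preference is typically modest, and C3 in A4 has no acidifying group through which a cis isomer could be corrected.
  - Radical generation must spare the C5 bromide.
  - A3 is an aryl allyl ether that can undergo Claisen rearrangement on heating.
- Comparison: the chosen plan sets both stereocentres in the fragment union itself, has a thermodynamic bias toward trans, and passes through acid 12, where C3 is epimerisable toward trans.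

**Alternative 2:** carbenoid C–H insertion.
- Cut: C2–C3 only.
- Forward: aryldiazoacetate A5 is decomposed by dirhodium tetrakis[N-phthaloyl-(S)-tert-leucinate], Rh2(S-PTTL)4, or its enantiomer. The carbenoid inserts into the benzylic ether C–H to give cis ester A6 (2R,3S). Base epimerisation at C3 gives trans ester A7 (2R,3R), which is reduced to 13 or taken directly through Heck coupling and a double ester reduction.
- Merits: this road has the firmest precedent of the four, and from commercial materials it is no longer than the chosen route. It is shorter if A7 is carried through the Heck step and both esters are reduced together.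
- Weak points:
  - It needs a diazo compound and a costly chiral rhodium catalyst.
  - It gives the wrong (cis) diastereomer first.
  - The correction passes through an ester enolate with O1 as a β-leaving group, so ring opening and reclosure can erode C2.
- Comparison: the chosen plan gives trans directly, joins two equal halves convergently, uses a recoverable sulfide and no precious metal in the stereo-defining step, and has no basic epimerisation. Because Alternative 2 is the better-precedented road, it is kept as the fallback for step 5.

**Alternative 3:** strain-release oxymercuration.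
- Cut: O1–C2, with C9 unmasked from a cyclopropane CH2.
- Forward: trans-diarylcyclopropane A8 (1S,2S) is treated with Hg(OCOCF3)2. The mercury attacks the CH2 carbon, the bond from it to the ring A-bearing carbon breaks, and the phenol oxygen captures that carbon with inversion. After NaCl work-up this gives organomercurial A9, and oxidative demercuration would lead to 13.
- Merits: the opening is stereospecific, so a trans cyclopropane gives the trans ring and its absolute configuration is carried over without new induction. C9 reaches the alcohol level in one further step.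
- Weak points:
  - The required regiochemistry is electronically disfavoured. The carbon on ring B carries an ortho oxygen and gives the better-stabilised benzylic cation, while ring A is only a weak para donor because its central methoxy group is twisted out of conjugation. Cleavage toward C3 or of the aryl–aryl-flanked bond therefore competes.
  - Hg(OCOCF3)2 is a strong aromatic mercurating agent for both electron-rich rings.
  - Enantioselective access to A8 is a multistep problem of its own.
  - Stoichiometric mercury is used.
  - Oxidative demercuration runs through a C9 radical that can also be reduced to methyl.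
- Comparison: this road offers stereospecific transfer of configuration. The chosen plan has unambiguous regiochemistry (the ylide carbon can only add to the nitroalkene β-carbon), a shorter route and no toxic metal.

Key step: step 5

Assumption: (2R,5R)-2,5-dimethylthiolane is taken to steer the ylide carbon into the 2R series, by analogy with the facial sense expected when its benzylic ylides transfer a benzylidene carbon to aldehydes. If the annulation shows the opposite sense, the (2S,5S) sulfide, made the same way from (2R,5R)-hexane-2,5-diol, replaces it and nothing else changes.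

## Route

Step 1
Reactants: 1 (2S,5S)-hexane-2,5-diol
Product: 2 (2S,5S)-hexane-2,5-diyl dimethanesulfonate
Conditions: MsCl, Et3N, CH2Cl2, 0 °C
Reagents that add atoms: methanesulfonyl chloride, CS(=O)(=O)Cl
Why: O-Sulfonylation of a secondary diol; no C–O bond is broken, so both centres stay S.

Step 2
Reactants: 2 (2S,5S)-hexane-2,5-diyl dimethanesulfonate
Product: 3 (2R,5R)-2,5-dimethylthiolane
Conditions: Na2S·9H2O, DMSO, 20 °C
Reagents that add atoms: sodium sulfide (as nonahydrate), [Na+].[Na+].[S-2]
Why: Double SN2 thioetherification: sulfide displaces one mesylate and the resulting thiolate closes the ring 5-exo-tet on the other, each with inversion, so (S,S)-2 gives the C2-symmetric (R,R)-thiolane.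

Step 3
Reactants: 3 (2R,5R)-2,5-dimethylthiolane; 4 3,4,5-trimethoxybenzyl bromide
Product: 5 (2R,5R)-2,5-dimethyl-1-(3,4,5-trimethoxybenzyl)thiolan-1-ium bromide
Conditions: acetone, 20 °C, 48 h; salt collected by filtration
Reagents that add atoms: none
Why: SN2 S-alkylation of a dialkyl sulfide by a reactive benzylic bromide; because the two sulfur lone pairs of 3 are related by the C2 axis, a single sulfonium salt without a sulfur stereocentre results.

Step 4
Reactants: 6 5-bromosalicylaldehyde; 7 nitromethane
Product: 8 4-bromo-2-[(E)-2-nitroethenyl]phenol
Conditions: NH4OAc, AcOH, 100 °C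
Reagents that add atoms: none
Why: Henry (nitroaldol) condensation with dehydration in the same pot; the conjugated E nitroalkene is the thermodynamic product and the free phenol is tolerated.

Step 5
Reactants: 8 4-bromo-2-[(E)-2-nitroethenyl]phenol; 5 (2R,5R)-2,5-dimethyl-1-(3,4,5-trimethoxybenzyl)thiolan-1-ium bromide
Product: 11 (2R,3S)-5-bromo-3-(nitromethyl)-2-(3,4,5-trimethoxyphenyl)-2,3-dihydro-1-benzofuran, via sulfonium ylide 9 (not isolated), via nitronate betaine 10 (not isolated)
Conditions: Cs2CO3 (2.2 equiv), 5 (1.2 equiv), MeCN, −20 °C → 20 °C; aq NH4Cl quench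
Reagents that add atoms: none
Why: Proposed new method: the closest known reaction type is the formal [4+1] annulation of 2-(2-nitrovinyl)phenols with acyl-stabilised sulfonium ylides, which gives trans-3-(nitromethyl)-2,3-dihydrobenzofurans; new here is a semi-stabilised benzylic ylide carried on an enantiopure sulfide. Cs2CO3 forms the phenoxide of 8 and, reversibly, ylide 9 from 5; the ylide carbon adds to the nitroalkene carbon attached to ring B (C2–C3 bond) to give betaine 10, the phenoxide oxygen then displaces the thiolane from the former ylide carbon by SN2 with inversion (O1–C2 bond) in a 5-exo-tet closure of ring C, and protonation of the nitronate on work-up gives 11. C2 is controlled by the C2-symmetric sulfide, whose methyl groups flank the ylide carbon and leave one face open for C–C bond formation, and the stereospecific SN2 step carries that choice into the product. C3 is controlled relative to C2: addition to a nitroalkene gives a stabilised nitronate and should be reversible, so the betaines equilibrate and the one that places ring A and the nitronate arm on opposite faces of the forming ring closes fastest, giving the trans product. The step needs the phenoxide to win over the nitronate, whose carbon would give a nitrocyclopropane (3-exo-tet) and whose oxygen an isoxazoline N-oxide; the phenoxide is held by ring B within reach of the backside of C2 in a five-membered transition state, the preference the acyl-ylide precedent shows. It also needs ylide formation to outrun direct O-benzylation of the phenoxide by 5, which the low temperature and the weak nucleophilicity of this conjugated, bromine-substituted phenoxide should favour.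

Step 6
Reactants: 11 (2R,3S)-5-bromo-3-(nitromethyl)-2-(3,4,5-trimethoxyphenyl)-2,3-dihydro-1-benzofuran
Product: 12 (2R,3R)-5-bromo-2-(3,4,5-trimethoxyphenyl)-2,3-dihydro-1-benzofuran-3-carboxylic acid
Conditions: NaNO2, AcOH, DMSO, 35 °C
Reagents that add atoms: water, O (supplies the carboxyl oxygens; it is formed in the nitrosation and present in the medium)
Why: Nitrite-mediated conversion of a primary nitroalkane to the carboxylic acid (nitrosation to a nitrolic acid, loss of nitrite to a nitrile oxide, hydrolysis through the hydroxamic acid) under mildly acidic conditions that avoid enolate formation and E1cB ring opening. The spatial arrangement at C3 is unchanged (the descriptor becomes R only because CO2H outranks C2), and trans is in any case the stable isomer.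

Step 7
Reactants: 12 (2R,3R)-5-bromo-2-(3,4,5-trimethoxyphenyl)-2,3-dihydro-1-benzofuran-3-carboxylic acid
Product: 13 [(2R,3S)-5-bromo-2-(3,4,5-trimethoxyphenyl)-2,3-dihydro-1-benzofuran-3-yl]methanol
Conditions: BH3·THF, THF, 0 → 20 °C; MeOH quench
Reagents that add atoms: none
Why: Chemoselective borane reduction of a carboxylic acid via the acyloxyborane; the aryl bromide and aryl ethers are inert, and the non-basic medium leaves C3 untouched.

Step 8
Reactants: 13 [(2R,3S)-5-bromo-2-(3,4,5-trimethoxyphenyl)-2,3-dihydro-1-benzofuran-3-yl]methanol; 14 methyl acrylate
Product: 15 methyl (E)-3-[(2R,3S)-3-(hydroxymethyl)-2-(3,4,5-trimethoxyphenyl)-2,3-dihydro-1-benzofuran-5-yl]prop-2-enoate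
Conditions: Pd(OAc)2 (5 mol %), P(o-tol)3, Et3N, DMF, 100 °C
Reagents that add atoms: none
Why: Mizoroki–Heck reaction: oxidative addition of the aryl bromide to zerovalent palladium formed in situ, syn carbopalladation of the acrylate and syn β-hydride elimination give the E cinnamate; the primary alcohol needs no protection and neither stereocentre is acidic at this stage.

Step 9
Reactants: 15 methyl (E)-3-[(2R,3S)-3-(hydroxymethyl)-2-(3,4,5-trimethoxyphenyl)-2,3-dihydro-1-benzofuran-5-yl]prop-2-enoate
Product: 16 (E)-3-[(2R,3S)-3-(hydroxymethyl)-2-(3,4,5-trimethoxyphenyl)-2,3-dihydro-1-benzofuran-5-yl]prop-2-en-1-ol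
Conditions: i-Bu2AlH (4 equiv), CH2Cl2, −78 °C; aq potassium sodium tartrate work-up
Reagents that add atoms: none
Why: 1,2-Reduction of an α,β-unsaturated ester to the allylic alcohol with diisobutylaluminium hydride; the free hydroxyl consumes one equivalent as its aluminium alkoxide, and the alkene geometry and both stereocentres are unaffected.

## Compound list

1 | (2S,5S)-hexane-2,5-diol | C[C@H](O)CC[C@H](C)O | starting material
2 | (2S,5S)-hexane-2,5-diyl dimethanesulfonate | C[C@H](OS(C)(=O)=O)CC[C@H](C)OS(C)(=O)=O | intermediate
3 | (2R,5R)-2,5-dimethylthiolane | C[C@@H]1CC[C@@H](C)S1 | intermediate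
4 | 3,4,5-trimethoxybenzyl bromide | COc1cc(CBr)cc(OC)c1OC | starting material
5 | (2R,5R)-2,5-dimethyl-1-(3,4,5-trimethoxybenzyl)thiolan-1-ium bromide | C[C@@H]1CC[C@@H](C)[S+]1Cc1cc(OC)c(OC)c(OC)c1.[Br-] | intermediate
6 | 5-bromosalicylaldehyde (5-bromo-2-hydroxybenzaldehyde) | O=Cc1cc(Br)ccc1O | starting material
7 | nitromethane | C[N+](=O)[O-] | starting material
8 | 4-bromo-2-[(E)-2-nitroethenyl]phenol | Oc1ccc(Br)cc1/C=C/[N+](=O)[O-] | intermediate
9 | (2R,5R)-2,5-dimethylthiolan-1-ium (3,4,5-trimethoxyphenyl)methanide, the benzylic sulfonium ylide | C[C@@H]1CC[C@@H](C)[S+]1[CH-]c1cc(OC)c(OC)c(OC)c1 | intermediate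
10 | cesium salt of the phenoxide–nitronate betaine: the former ylide carbon (future C2, still bearing the thiolanium group and ring A) is bonded to the ring B benzylic carbon (future C3), which carries the nitronate CH=NO2 arm | COc1cc([C@H]([C@H](C=[N+]([O-])[O-])c2cc(Br)ccc2[O-])[S+]2[C@H](C)CC[C@H]2C)cc(OC)c1OC.[Cs+] | intermediate
11 | (2R,3S)-5-bromo-3-(nitromethyl)-2-(3,4,5-trimethoxyphenyl)-2,3-dihydro-1-benzofuran (trans) | COc1cc([C@@H]2Oc3ccc(Br)cc3[C@H]2C[N+](=O)[O-])cc(OC)c1OC | intermediate
12 | (2R,3R)-5-bromo-2-(3,4,5-trimethoxyphenyl)-2,3-dihydro-1-benzofuran-3-carboxylic acid (trans) | COc1cc([C@@H]2Oc3ccc(Br)cc3[C@H]2C(=O)O)cc(OC)c1OC | intermediate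
13 | [(2R,3S)-5-bromo-2-(3,4,5-trimethoxyphenyl)-2,3-dihydro-1-benzofuran-3-yl]methanol (trans) | COc1cc([C@@H]2Oc3ccc(Br)cc3[C@H]2CO)cc(OC)c1OC | intermediate
14 | methyl acrylate | C=CC(=O)OC | starting material
15 | methyl (E)-3-[(2R,3S)-3-(hydroxymethyl)-2-(3,4,5-trimethoxyphenyl)-2,3-dihydro-1-benzofuran-5-yl]prop-2-enoate | COc1cc([C@@H]2Oc3ccc(/C=C/C(=O)OC)cc3[C@H]2CO)cc(OC)c1OC | intermediate
16 | (E)-3-[(2R,3S)-3-(hydroxymethyl)-2-(3,4,5-trimethoxyphenyl)-2,3-dihydro-1-benzofuran-5-yl]prop-2-en-1-ol | COc1cc([C@@H]2Oc3ccc(/C=C/CO)cc3[C@H]2CO)cc(OC)c1OC | target

## Step count and least certain steps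

Total steps: 9. Longest linear sequence: 8 steps (steps 1, 2, 3, 5, 6, 7, 8, 9 from diol 1); the branch to 8 is the single step 4.

**Step 5 (key step, proposed new method).** Three processes can defeat it.
- The sulfonium salt may benzylate the phenoxide oxygen directly before enough ylide has formed, consuming both partners.
- A semi-stabilised ylide adds faster and less reversibly than an acyl ylide, so the betaine may partition into nitronate C-alkylation (cyclopropane formation) or nitronate O-alkylation instead of phenoxide closure, and trans selectivity may suffer.
- Facial discrimination by the dimethylthiolane may be incomplete. If addition is reversible, the product ratio is set by the relative cyclisation rates of the equilibrating betaines and not by the ylide face alone.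

A moderate enantiomeric excess could be raised at acid 12 by crystallising a salt with an enantiopure amine.

Fallback, by known carbenoid chemistry, setting out from benzyl bromide 4 and returning at alcohol 13: commercial methyl 2-(5-bromo-2-hydroxyphenyl)acetate F1 is O-alkylated with 4 (K2CO3, DMF) to give methyl 2-[5-bromo-2-(3,4,5-trimethoxybenzyloxy)phenyl]acetate F2. Diazo transfer with 4-acetamidobenzenesulfonyl azide and DBU gives methyl 2-[5-bromo-2-(3,4,5-trimethoxybenzyloxy)phenyl]-2-diazoacetate F3. Rh2(S-PTTL)4, or its enantiomer, whichever delivers the 2R series, effects intramolecular benzylic C–H insertion to methyl (2R,3S)-cis-5-bromo-2-(3,4,5-trimethoxyphenyl)-2,3-dihydro-1-benzofuran-3-carboxylate F4. NaOMe in MeOH epimerises C3 to methyl (2R,3R)-trans-5-bromo-2-(3,4,5-trimethoxyphenyl)-2,3-dihydro-1-benzofuran-3-carboxylate F5. LiBH4 in THF reduces the ester to 13, and steps 8 and 9 follow unchanged.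

**Step 6.** The nitrosative conversion may stall at the nitrolic or hydroxamic acid stage, the nitrile oxide intermediate may dimerise, or the electron-rich ring A may undergo competing nitrosation. Epimerisation at C3 is unlikely to matter because trans is favoured.

Fallback, setting out from 11 and returning at 13: the nitronate of 11 (NaOMe, MeOH, 0 °C) is added to NH4OAc-buffered aqueous TiCl3 (reductive Nef reaction) to give (2R,3R)-5-bromo-2-(3,4,5-trimethoxyphenyl)-2,3-dihydro-1-benzofuran-3-carbaldehyde F6. This is reduced at once with NaBH4 to 13, bypassing acid 12 and the borane step.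

**Step 3.** S-Alkylation by an electron-rich benzylic bromide is reversible because bromide can dealkylate the salt. Failure to crystallise, or carry-over of free benzyl bromide, would feed direct phenol benzylation in step 5.

Fallback, setting out from sulfide 3 and returning at 11: 3,4,5-trimethoxybenzyl alcohol F7 and 3 are combined with HBF4·OEt2 in CH2Cl2 to give (2R,5R)-2,5-dimethyl-1-(3,4,5-trimethoxybenzyl)thiolan-1-ium tetrafluoroborate F8 through the benzylic cation. This non-nucleophilic salt replaces 5 in step 5.

**Step 8.** Oxidative addition to an aryl bromide para to an alkoxy group is slow. Catalyst decomposition and hydrodebromination (hydride delivered from the free alcohol or the amine) may then compete with coupling.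

Fallback, setting out from 13 and returning at 16: Suzuki–Miyaura coupling of 13 with (E)-tert-butyldimethyl{[3-(4,4,5,5-tetramethyl-1,3,2-dioxaborolan-2-yl)prop-2-en-1-yl]oxy}silane F9 (PdCl2(dppf), K2CO3, dioxane/water, 80 °C) gives the silyl ether tert-butyl{[(E)-3-[(2R,3S)-3-(hydroxymethyl)-2-(3,4,5-trimethoxyphenyl)-2,3-dihydro-1-benzofuran-5-yl]prop-2-en-1-yl]oxy}dimethylsilane F10. Tetrabutylammonium fluoride in THF then frees 16, bypassing ester 15 and step 9.

## Further compounds

F1 | step 5 | methyl 2-(5-bromo-2-hydroxyphenyl)acetate | COC(=O)Cc1cc(Br)ccc1O
F2 | step 5 | methyl 2-[5-bromo-2-(3,4,5-trimethoxybenzyloxy)phenyl]acetate | COC(=O)Cc1cc(Br)ccc1OCc1cc(OC)c(OC)c(OC)c1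
F3 | step 5 | methyl 2-[5-bromo-2-(3,4,5-trimethoxybenzyloxy)phenyl]-2-diazoacetate | COC(=O)C(=[N+]=[N-])c1cc(Br)ccc1OCc1cc(OC)c(OC)c(OC)c1
F4 | step 5 | methyl (2R,3S)-cis-5-bromo-2-(3,4,5-trimethoxyphenyl)-2,3-dihydro-1-benzofuran-3-carboxylate | COc1cc([C@@H]2Oc3ccc(Br)cc3[C@@H]2C(=O)OC)cc(OC)c1OC
F5 | step 5 | methyl (2R,3R)-trans-5-bromo-2-(3,4,5-trimethoxyphenyl)-2,3-dihydro-1-benzofuran-3-carboxylate | COc1cc([C@@H]2Oc3ccc(Br)cc3[C@H]2C(=O)OC)cc(OC)c1OC
F6 | step 6 | (2R,3R)-5-bromo-2-(3,4,5-trimethoxyphenyl)-2,3-dihydro-1-benzofuran-3-carbaldehyde | COc1cc([C@@H]2Oc3ccc(Br)cc3[C@H]2C=O)cc(OC)c1OC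
F7 | step 3 | 3,4,5-trimethoxybenzyl alcohol | COc1cc(CO)cc(OC)c1OC
F8 | step 3 | (2R,5R)-2,5-dimethyl-1-(3,4,5-trimethoxybenzyl)thiolan-1-ium tetrafluoroborate | C[C@@H]1CC[C@@H](C)[S+]1Cc1cc(OC)c(OC)c(OC)c1.F[B-](F)(F)F
F9 | step 8 | (E)-tert-butyldimethyl{[3-(4,4,5,5-tetramethyl-1,3,2-dioxaborolan-2-yl)prop-2-en-1-yl]oxy}silane | CC(C)(C)[Si](C)(C)OC/C=C/B1OC(C)(C)C(C)(C)O1
F10 | step 8 | tert-butyl{[(E)-3-[(2R,3S)-3-(hydroxymethyl)-2-(3,4,5-trimethoxyphenyl)-2,3-dihydro-1-benzofuran-5-yl]prop-2-en-1-yl]oxy}dimethylsilane | COc1cc([C@@H]2Oc3ccc(/C=C/CO[Si](C)(C)C(C)(C)C)cc3[C@H]2CO)cc(OC)c1OC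
A1 | alternative 1 | (S)-1-(3,4,5-trimethoxyphenyl)prop-2-en-1-ol | COc1cc([C@H](C=C)O)cc(OC)c1OC
A2 | alternative 1 | 4-bromo-2-iodophenol | Oc1ccc(Br)cc1I
A3 | alternative 1 | (R)-4-bromo-2-iodo-1-{[1-(3,4,5-trimethoxyphenyl)prop-2-en-1-yl]oxy}benzene | COc1cc([C@@H](C=C)Oc2ccc(Br)cc2I)cc(OC)c1OC
A4 | alternative 1 | (2R,3S)-trans-5-bromo-3-[(2,2,6,6-tetramethylpiperidin-1-yloxy)methyl]-2-(3,4,5-trimethoxyphenyl)-2,3-dihydro-1-benzofuran | COc1cc([C@@H]2Oc3ccc(Br)cc3[C@H]2CON4C(C)(C)CCCC4(C)C)cc(OC)c1OC
A5 | alternative 2 | methyl 2-[5-bromo-2-(3,4,5-trimethoxybenzyloxy)phenyl]-2-diazoacetate | COC(=O)C(=[N+]=[N-])c1cc(Br)ccc1OCc1cc(OC)c(OC)c(OC)c1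
A6 | alternative 2 | methyl (2R,3S)-cis-5-bromo-2-(3,4,5-trimethoxyphenyl)-2,3-dihydro-1-benzofuran-3-carboxylate | COc1cc([C@@H]2Oc3ccc(Br)cc3[C@@H]2C(=O)OC)cc(OC)c1OC
A7 | alternative 2 | methyl (2R,3R)-trans-5-bromo-2-(3,4,5-trimethoxyphenyl)-2,3-dihydro-1-benzofuran-3-carboxylate | COc1cc([C@@H]2Oc3ccc(Br)cc3[C@H]2C(=O)OC)cc(OC)c1OC
A8 | alternative 3 | 4-bromo-2-[(1S,2S)-2-(3,4,5-trimethoxyphenyl)cyclopropyl]phenol (trans) | COc1cc([C@H]2C[C@@H]2c2cc(Br)ccc2O)cc(OC)c1OC
A9 | alternative 3 | (2R,3R)-trans-5-bromo-3-(chloromercuriomethyl)-2-(3,4,5-trimethoxyphenyl)-2,3-dihydro-1-benzofuran | COc1cc([C@@H]2Oc3ccc(Br)cc3[C@H]2C[Hg]Cl)cc(OC)c1OC
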